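**Strategy.** Everything rests on disconnecting the aryl ketone between the carbonyl carbon and C1' of the phloroglucinol ring A. Ring A is carried as its tris-MOM ether with the C3' prenyl group already installed; its two remaining C–H positions (C1', C5') are mirror-equivalent and each lies between two MOM oxygens. Directed ortho-lithiation therefore gives one aryllithium, which acylates the Weinreb amide of the fully functionalised ring-B propanoic acid (free C3 phenol, C4 methoxy, C5 prenyl). This polarity-reversed Friedel–Crafts union forges the complete diprenylated dihydrochalcone skeleton in one operation under non-acidic conditions that both prenyl groups tolerate; mild acid methanolysis then frees the three ring-A phenols.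

Key step: step 7

Assumption: phloroglucinol, 3-bromo-4,5-dihydroxybenzaldehyde and the reagents named below are taken as commercial. The target has no stereocentre and no E/Z-isomeric double bond, so no step has to control configuration.

**Step 1**
Reactants: 1 phloroglucinol (benzene-1,3,5-triol)
Product: 2 1,3,5-tris(methoxymethoxy)benzene
Conditions: NaH (3.6 equiv), MOMCl (3.6 equiv), DMF, 0 °C → rt
Reagents that add atoms: chloromethyl methyl ether (MOMCl), COCCl
Why: Williamson-type O-alkylation of the three sodium phenoxides with the hard, oxocarbenium-like electrophile MOMCl should go at oxygen and install the acetal ethers that later direct both lithiations.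

**Step 2**
Reactants: 2 1,3,5-tris(methoxymethoxy)benzene
Product: 4 1,3,5-tris(methoxymethoxy)-2-(3-methylbut-2-en-1-yl)benzene, via aryllithium 3 (not isolated)
Conditions: n-BuLi (1.1 equiv), THF, 0 °C, 1 h; then CuI (10 mol %), prenyl bromide (1.2 equiv), −78 °C → rt
Reagents that add atoms: 1-bromo-3-methylbut-2-ene (prenyl bromide), CC(C)=CCBr
Why: Directed ortho-metalation: every ring C–H of 2 lies between two chelating MOM ethers, so one aryllithium forms, and its copper-catalysed SN2 allylation at the unhindered CH2 of prenyl bromide should give the linear prenyl arene.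

**Step 3**
Reactants: 5 3-bromo-4,5-dihydroxybenzaldehyde
Product: 6 3-bromo-5-hydroxy-4-methoxybenzaldehyde
Conditions: MeI (1.05 equiv), Li2CO3 (1.1 equiv), DMF, 40 °C
Reagents that add atoms: iodomethane, CI
Why: Selective Williamson etherification: the C4 hydroxyl, para to the aldehyde and ortho to bromine, is by far the more acidic, so the weak base forms only this phenoxide and methylation should stop at the mono-ether.

**Step 4**
Reactants: 6 3-bromo-5-hydroxy-4-methoxybenzaldehyde
Product: 9 3-(3-bromo-5-hydroxy-4-methoxyphenyl)propanoic acid, via arylidene Meldrum's acid 7 (not isolated), via benzyl Meldrum's acid 8 (not isolated)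
Conditions: Meldrum's acid (1.05 equiv), HCO2H/Et3N (5:2), rt, then 95–100 °C
Reagents that add atoms: Meldrum's acid (2,2-dimethyl-1,3-dioxane-4,6-dione), CC1(C)OC(=O)CC(=O)O1
Why: Reductive Knoevenagel sequence: condensation gives 7, formate delivers hydride to this strong Michael acceptor to give 8, and the hot medium hydrolyses and decarboxylates 8 to the propanoic acid, none of which should touch the aryl bromide or the phenol.

**Step 5**
Reactants: 9 3-(3-bromo-5-hydroxy-4-methoxyphenyl)propanoic acid
Product: 10 3-(3-bromo-5-hydroxy-4-methoxyphenyl)-N-methoxy-N-methylpropanamide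
Conditions: MeNHOMe·HCl (1.3 equiv), EDC·HCl (1.3 equiv), HOBt (0.2 equiv), N-methylmorpholine (3 equiv), CH2Cl2, 0 °C → rt
Reagents that add atoms: N,O-dimethylhydroxylamine hydrochloride, CNOC.Cl
Why: Carbodiimide amide coupling through the HOBt active ester; the amine is far more nucleophilic than the phenol, and any aryl ester formed should be aminolysed to the same amide.

**Step 6**
Reactants: 10 3-(3-bromo-5-hydroxy-4-methoxyphenyl)-N-methoxy-N-methylpropanamide
Product: 11 3-[3-hydroxy-4-methoxy-5-(3-methylbut-2-en-1-yl)phenyl]-N-methoxy-N-methylpropanamide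
Conditions: tributyl(prenyl)stannane (1.5 equiv), Pd(PPh3)4 (5 mol %), DMF, 100 °C
Reagents that add atoms: tributyl(3-methylbut-2-en-1-yl)stannane, CCCC[Sn](CCCC)(CCCC)CC=C(C)C
Why: Stille coupling: oxidative addition of Pd(0) into the Ar–Br bond, transmetalation from the allylic stannane and reductive elimination at the less hindered CH2 terminus should give the linear prenyl group under neutral conditions that tolerate the free phenol and the Weinreb amide.

**Step 7 (key step)**
Reactants: 4 1,3,5-tris(methoxymethoxy)-2-(3-methylbut-2-en-1-yl)benzene; 11 3-[3-hydroxy-4-methoxy-5-(3-methylbut-2-en-1-yl)phenyl]-N-methoxy-N-methylpropanamide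
Product: 14 3-[3-hydroxy-4-methoxy-5-(3-methylbut-2-en-1-yl)phenyl]-1-[2,4,6-tris(methoxymethoxy)-3-(3-methylbut-2-en-1-yl)phenyl]propan-1-one, via aryllithium 12 (not isolated), via tetrahedral dilithium adduct 13 (not isolated)
Conditions: 4 (2.3 equiv), n-BuLi (2.2 equiv), THF, 0 °C, 1 h; then 11 (1.0 equiv), −78 → 0 °C; sat. aq NH4Cl
Reagents that add atoms: none
Why: n-BuLi is pre-complexed by the MOM ethers on C2' and C6' and removes the C1'–H lying between them (directed ortho-metalation); because C1' and C5' of 4 are related by the mirror plane through C3' and C6', only one aryllithium (12) can form. The first equivalent of 12 deprotonates the C3 phenol of 11 (returning 4, which is recovered), and the second adds to the amide carbonyl to give the N-methoxy-chelated tetrahedral adduct 13, which collapses to ketone 14 only on aqueous quench, so over-addition is excluded (Weinreb ketone synthesis). The closest known reaction type is the acylation of ortho-lithiated MOM-protected phenols with N-methoxy-N-methylamides. No ring is closed and no stereocentre is created (the carbinolamine centre of 13 is lost on collapse). The step needs ring metalation instead of lateral metalation at the benzylic/allylic CH2 of the C3' prenyl group, and addition instead of α-deprotonation of the amide; the two flanking chelating MOM groups should secure the first, and the low basicity but high carbonyl affinity of the 2,6-dialkoxyaryllithium at low temperature the second. Both prenyl groups, which rule out Friedel–Crafts or Hoesch conditions, should be untouched by this acid-free union.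

**Step 8**
Reactants: 14 3-[3-hydroxy-4-methoxy-5-(3-methylbut-2-en-1-yl)phenyl]-1-[2,4,6-tris(methoxymethoxy)-3-(3-methylbut-2-en-1-yl)phenyl]propan-1-one
Product: 15 3-[3-hydroxy-4-methoxy-5-(3-methylbut-2-en-1-yl)phenyl]-1-[2,4,6-trihydroxy-3-(3-methylbut-2-en-1-yl)phenyl]propan-1-one (target)
Conditions: HCl (ca. 1 M) in MeOH, rt
Reagents that add atoms: none
Why: Acid-catalysed acetal methanolysis (MOM cleavage by transacetalisation to dimethoxymethane) should be faster in dilute methanolic HCl at room temperature than protonation of the trisubstituted prenyl alkenes, and the dihydrochalcone cannot cyclise to a flavanone.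

**Compound list**

1 | phloroglucinol (benzene-1,3,5-triol) | Oc1cc(O)cc(O)c1 | starting material
2 | 1,3,5-tris(methoxymethoxy)benzene | COCOc1cc(OCOC)cc(OCOC)c1 | intermediate
3 | [2,4,6-tris(methoxymethoxy)phenyl]lithium (aryllithium, not isolated) | [Li]c1c(OCOC)cc(OCOC)cc1OCOC | intermediate
4 | 1,3,5-tris(methoxymethoxy)-2-(3-methylbut-2-en-1-yl)benzene | COCOc1cc(OCOC)c(CC=C(C)C)c(OCOC)c1 | intermediate
5 | 3-bromo-4,5-dihydroxybenzaldehyde | O=Cc1cc(O)c(O)c(Br)c1 | starting material
6 | 3-bromo-5-hydroxy-4-methoxybenzaldehyde | COc1c(O)cc(C=O)cc1Br | intermediate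
7 | 5-[(3-bromo-5-hydroxy-4-methoxyphenyl)methylidene]-2,2-dimethyl-1,3-dioxane-4,6-dione (arylidene Meldrum's acid, not isolated) | COc1c(O)cc(C=C2C(=O)OC(C)(C)OC2=O)cc1Br | intermediate
8 | 5-[(3-bromo-5-hydroxy-4-methoxyphenyl)methyl]-2,2-dimethyl-1,3-dioxane-4,6-dione (benzyl Meldrum's acid, not isolated) | COc1c(O)cc(CC2C(=O)OC(C)(C)OC2=O)cc1Br | intermediate
9 | 3-(3-bromo-5-hydroxy-4-methoxyphenyl)propanoic acid | COc1c(O)cc(CCC(=O)O)cc1Br | intermediate
10 | 3-(3-bromo-5-hydroxy-4-methoxyphenyl)-N-methoxy-N-methylpropanamide | COc1c(O)cc(CCC(=O)N(C)OC)cc1Br | intermediate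
11 | 3-[3-hydroxy-4-methoxy-5-(3-methylbut-2-en-1-yl)phenyl]-N-methoxy-N-methylpropanamide | COc1c(O)cc(CCC(=O)N(C)OC)cc1CC=C(C)C | intermediate
12 | [2,4,6-tris(methoxymethoxy)-3-(3-methylbut-2-en-1-yl)phenyl]lithium (aryllithium, not isolated) | [Li]c1c(OCOC)cc(OCOC)c(CC=C(C)C)c1OCOC | intermediate
13 | tetrahedral dilithium adduct of 12 and the lithium phenoxide of 11 (racemic at the transient carbinolamine carbon, not isolated) | COc1c([O-])cc(CCC([O-])(N(C)OC)c2c(OCOC)cc(OCOC)c(CC=C(C)C)c2OCOC)cc1CC=C(C)C.[Li+].[Li+] | intermediate
14 | 3-[3-hydroxy-4-methoxy-5-(3-methylbut-2-en-1-yl)phenyl]-1-[2,4,6-tris(methoxymethoxy)-3-(3-methylbut-2-en-1-yl)phenyl]propan-1-one | COc1c(O)cc(CCC(=O)c2c(OCOC)cc(OCOC)c(CC=C(C)C)c2OCOC)cc1CC=C(C)C | intermediate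
15 | 3,2',4',6'-tetrahydroxy-4-methoxy-3',5-diprenyldihydrochalcone | COc1c(O)cc(CCC(=O)c2c(O)cc(O)c(CC=C(C)C)c2O)cc1CC=C(C)C | target

**Step count.** Total: 8 steps. Longest linear sequence: 6 steps (steps 3–8, from 5); the ring-A branch (steps 1–2) joins at step 7.

**Steps most likely to fail**

Step 7 (key step). The hindered 2,6-dialkoxyaryllithium may add sluggishly to the amide carbonyl, so that proton transfer from the amide α-CH2 takes over and the amide is returned. The fallback sets out from 11 and comes back at 14. Amide 11 would be reduced with DIBAL-H (THF, −78 °C) to the far more electrophilic aldehyde 3-[3-hydroxy-4-methoxy-5-(3-methylbut-2-en-1-yl)phenyl]propanal F1. Addition of aryllithium 12 (2.2 equiv, −78 °C) should then give the racemic benzylic alcohol 3-[3-hydroxy-4-methoxy-5-(3-methylbut-2-en-1-yl)phenyl]-1-[2,4,6-tris(methoxymethoxy)-3-(3-methylbut-2-en-1-yl)phenyl]propan-1-ol F2. Oxidation of this activated benzylic alcohol with MnO2 in CH2Cl2, which spares the phenol and the prenyl groups, should deliver ketone 14.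

Step 8. During MOM cleavage the acid may trigger cyclisation of the C3' prenyl group onto the freed C2' or C4' hydroxyl (chroman formation) or Markovnikov addition of HCl or methanol to a prenyl double bond. The fallback sets out from 1 and comes back at 15, replacing the acid-labile MOM groups by fluoride-labile SEM groups. Phloroglucinol 1 would be converted with SEMCl/NaH into 1,3,5-tris{[2-(trimethylsilyl)ethoxy]methoxy}benzene F3. Lithiation and prenylation as in step 2 should give 2-(3-methylbut-2-en-1-yl)-1,3,5-tris{[2-(trimethylsilyl)ethoxy]methoxy}benzene F4. Lithiation and union with 11 as in step 7 should give the tris-SEM ketone 3-[3-hydroxy-4-methoxy-5-(3-methylbut-2-en-1-yl)phenyl]-1-[3-(3-methylbut-2-en-1-yl)-2,4,6-tris{[2-(trimethylsilyl)ethoxy]methoxy}phenyl]propan-1-one F5. The SEM groups would then be removed with TBAF in THF/DMPU at 60 °C, with ethylenediamine added to trap the formaldehyde released, giving 15 without any acid.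

Step 6. Oxidative addition into the electron-rich, ortho-methoxylated aryl bromide may be slow; meanwhile the allylic stannane may be protodestannylated by the phenol, or may couple through its γ-carbon to give the reverse-prenyl (1,1-dimethylallyl) isomer. The fallback sets out from 10 and comes back at 11, building the prenyl group in two stages. Stille coupling of 10 with the less hindered, regiochemically unambiguous allyltributylstannane (Pd(PPh3)4, DMF, 90 °C) should give 3-[3-hydroxy-4-methoxy-5-(prop-2-en-1-yl)phenyl]-N-methoxy-N-methylpropanamide F6. Olefin cross-metathesis of this terminal alkene with excess 2-methylbut-2-ene (second-generation ruthenium–NHC benzylidene catalyst, CH2Cl2, 40 °C) should convert the allyl group into the prenyl group of 11.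

**Further compounds**

F1 | step 7 | 3-[3-hydroxy-4-methoxy-5-(3-methylbut-2-en-1-yl)phenyl]propanal | COc1c(O)cc(CCC=O)cc1CC=C(C)C
F2 | step 7 | 3-[3-hydroxy-4-methoxy-5-(3-methylbut-2-en-1-yl)phenyl]-1-[2,4,6-tris(methoxymethoxy)-3-(3-methylbut-2-en-1-yl)phenyl]propan-1-ol (racemic) | COc1c(O)cc(CCC(O)c2c(OCOC)cc(OCOC)c(CC=C(C)C)c2OCOC)cc1CC=C(C)C
F3 | step 8 | 1,3,5-tris{[2-(trimethylsilyl)ethoxy]methoxy}benzene | C[Si](C)(C)CCOCOc1cc(OCOCC[Si](C)(C)C)cc(OCOCC[Si](C)(C)C)c1
F4 | step 8 | 2-(3-methylbut-2-en-1-yl)-1,3,5-tris{[2-(trimethylsilyl)ethoxy]methoxy}benzene | C[Si](C)(C)CCOCOc1cc(OCOCC[Si](C)(C)C)c(CC=C(C)C)c(OCOCC[Si](C)(C)C)c1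
F5 | step 8 | 3-[3-hydroxy-4-methoxy-5-(3-methylbut-2-en-1-yl)phenyl]-1-[3-(3-methylbut-2-en-1-yl)-2,4,6-tris{[2-(trimethylsilyl)ethoxy]methoxy}phenyl]propan-1-one | COc1c(O)cc(CCC(=O)c2c(OCOCC[Si](C)(C)C)cc(OCOCC[Si](C)(C)C)c(CC=C(C)C)c2OCOCC[Si](C)(C)C)cc1CC=C(C)C
F6 | step 6 | 3-[3-hydroxy-4-methoxy-5-(prop-2-en-1-yl)phenyl]-N-methoxy-N-methylpropanamide | COc1c(O)cc(CCC(=O)N(C)OC)cc1CC=C
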